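**Retrosynthetic overview**

1. Labels: ring C1 (CH2OAc), C2 (CHO), C3 (stereocentre), C4, C5; C1′ is the side-chain CH(CHO) on C3. The two formyl groups stand 1,5 across C2–C3–C1′, which is an opened 2-methoxy-3,4-dihydro-2H-pyran (ring B: O, acetal C, C2, C3, C1′, enol-ether CH). The C1=C2 bond is what remains of a leaving group on C1, β to the C2 formyl group.
2. Key disconnection: C2–C3 and O–CH(OMe), formed together by an intramolecular inverse-demand oxa-Diels–Alder reaction of (E)-enal 22 with its tethered enol ether. Cyclopentane ring A and the temporary ring B close in that one step; ring B is opened again at the end.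
3. Precursor 22 comes from aldehyde 13 and formyl ylide 21 (Wittig at C3=C1′). Aldehyde 13 comes from Sharpless epoxide 6, whose quaternary C1 relays its chirality to C3 and is then flattened.
4. The C1–O and CH2–O oxygens travel as benzyl ethers and become acetates after the cycloaddition.
5. Order: C1 (epoxidation) → enol ether → enal → rings A and B → benzyl/acetate exchange → ring B opened (C1′ set) and AcOH lost (C1=C2).

Key step: step 15

Remarks on the chemistry:
- (3-Bromopropoxy)(tert-butyl)dimethylsilane, the TBS ether of 3-bromopropan-1-ol, is taken as a purchased starting material.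
- The oxygen on C1 is a benzyl ether during the cycloaddition and an acetate at the unmasking stage. Acetate leaves a β-acyloxy aldehyde on brief contact with Et3N, whereas loss of methanol would need conditions that also enolise the C1′ aldehyde.
- Step 6 is expected to give both enol-ether geometries; the (E)-isomer is separated and numbered. The acetal carbon of 23–25 is left undefined because it is lost in step 18.

**Route**

Step 1
Reactants: 1 (3-bromopropoxy)(tert-butyl)dimethylsilane; 2 prop-2-yn-1-ol (propargyl alcohol)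
Product: 5 5-[(tert-butyldimethylsilyl)oxy]-2-methylidenepentan-1-ol, via Grignard reagent 3 (not isolated), via alkenylmagnesium alkoxide 4 (not isolated)
Conditions: Mg, THF, 40 °C (1 to 3, 2.5 equiv); then 2, CuI (10 mol%), THF, −10 °C → rt; aq. NH4Cl
Reagents that add atoms: none
Why: Copper-catalysed carbomagnesiation of propargyl alcohol, in which the magnesium alkoxide directs anti addition of the alkyl group to the internal alkyne carbon and protonation on work-up leaves the 2-substituted allylic alcohol; no stereocentre is formed.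

Step 2
Reactants: 5 5-[(tert-butyldimethylsilyl)oxy]-2-methylidenepentan-1-ol
Product: 6 [(2S)-2-{3-[(tert-butyldimethylsilyl)oxy]propyl}oxiran-2-yl]methanol
Conditions: Ti(OiPr)4 (10 mol%), L-(+)-diisopropyl tartrate (12 mol%), tBuOOH (2 equiv), 4 Å MS, CH2Cl2, −20 °C
Reagents that add atoms: tert-butyl hydroperoxide, CC(C)(C)OO
Why: Sharpless asymmetric epoxidation of a 2-substituted allylic alcohol; L-(+)-tartrate delivers oxygen in the sense that gives (S)-glycidol from allyl alcohol, which sets C1 as (S)-6, and the catalytic, sieve-dried conditions keep the 2,2-disubstituted epoxide from being opened.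

Step 3
Reactants: 6 [(2S)-2-{3-[(tert-butyldimethylsilyl)oxy]propyl}oxiran-2-yl]methanol
Product: 8 tert-butyl{[(4S)-4,5-bis(benzyloxy)-4-{[(4-methoxybenzyl)oxy]methyl}pentyl]oxy}dimethylsilane, via disodium dialkoxide 7 (not isolated)
Conditions: 4-MeOC6H4CH2OH (3 equiv), NaH, DMF, 60 °C; then NaH, BnBr (excess), Bu4NI (cat.), 0 °C → rt
Reagents that add atoms: 4-methoxybenzyl alcohol, COc1ccc(CO)cc1; benzyl bromide, BrCc1ccccc1
Why: SN2 opening of the epoxide by the alkoxide at its unsubstituted CH2 leaves the C1–O bond and thus the configuration untouched (the Payne rearrangement of this 2-substituted glycidol only regenerates the same enantiomer), and Williamson benzylation of the primary and tertiary alkoxides in the same flask gives three ether groups that cannot migrate between the two CH2O arms, a migration that would racemise C1.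

Step 4
Reactants: 8 tert-butyl{[(4S)-4,5-bis(benzyloxy)-4-{[(4-methoxybenzyl)oxy]methyl}pentyl]oxy}dimethylsilane
Product: 9 (2R)-2-(benzyloxy)-2-[(benzyloxy)methyl]-5-[(tert-butyldimethylsilyl)oxy]pentan-1-ol
Conditions: DDQ (1.3 equiv), CH2Cl2/pH 7 buffer, 0 °C
Reagents that add atoms: none
Why: Oxidative cleavage of the p-methoxybenzyl ether by DDQ, which is much faster than attack on the two plain benzyl ethers, frees only the arm that becomes C2.

Step 5
Reactants: 9 (2R)-2-(benzyloxy)-2-[(benzyloxy)methyl]-5-[(tert-butyldimethylsilyl)oxy]pentan-1-ol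
Product: 10 (2S)-2-(benzyloxy)-2-[(benzyloxy)methyl]-5-[(tert-butyldimethylsilyl)oxy]pentanal
Conditions: Dess–Martin periodinane, CH2Cl2, 0 °C → rt
Reagents that add atoms: none
Why: Dess–Martin oxidation of the neopentyl-type primary alcohol; the aldehyde has no α-hydrogen, so C1 cannot epimerise.

Step 6
Reactants: 10 (2S)-2-(benzyloxy)-2-[(benzyloxy)methyl]-5-[(tert-butyldimethylsilyl)oxy]pentanal
Product: 11 tert-butyl{[(4R,5E)-4-(benzyloxy)-4-[(benzyloxy)methyl]-6-methoxyhex-5-en-1-yl]oxy}dimethylsilane
Conditions: (MeOCH2)PPh3Cl, KN(SiMe3)2, THF, 0 °C; then 10, 0 °C → rt; chromatography on Et3N-deactivated silica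
Reagents that add atoms: (methoxymethyl)triphenylphosphonium chloride, [Cl-].COC[P+](c1ccccc1)(c1ccccc1)c1ccccc1
Why: Wittig methoxymethylenation of the electrophilic α-alkoxy aldehyde installs the enol ether whose β-carbon is C2; ethers and the silyl group are inert to the ylide, and the (E)-isomer is separated from the (Z)-isomer.

Step 7
Reactants: 11 tert-butyl{[(4R,5E)-4-(benzyloxy)-4-[(benzyloxy)methyl]-6-methoxyhex-5-en-1-yl]oxy}dimethylsilane
Product: 12 (4R,5E)-4-(benzyloxy)-4-[(benzyloxy)methyl]-6-methoxyhex-5-en-1-ol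
Conditions: Bu4NF, THF, 0 °C
Reagents that add atoms: none
Why: Fluoride cleavage of the primary silyl ether under basic conditions, which the acid-labile γ-alkoxy enol ether tolerates.

Step 8
Reactants: 12 (4R,5E)-4-(benzyloxy)-4-[(benzyloxy)methyl]-6-methoxyhex-5-en-1-ol
Product: 13 (4R,5E)-4-(benzyloxy)-4-[(benzyloxy)methyl]-6-methoxyhex-5-enal
Conditions: SO3·pyridine, DMSO, iPr2NEt, CH2Cl2, 0 °C
Reagents that add atoms: none
Why: Parikh–Doering oxidation stops at the aldehyde and stays basic throughout, which protects the enol ether and the tertiary allylic ether.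

Step 9
Reactants: 14 geranyl bromide, (2E)-1-bromo-3,7-dimethylocta-2,6-diene
Product: 15 ethyl (4E)-5,9-dimethyldeca-4,8-dienoate
Conditions: LiN(iPr)2, EtOAc, THF, −78 °C; then 14, DMPU, −78 → −20 °C
Reagents that add atoms: ethyl acetate, CCOC(C)=O
Why: Alkylation of the lithium enolate of ethyl acetate by SN2 at the primary allylic bromide adds the two carbons needed and leaves the (E)-alkene untouched.

Step 10
Reactants: 15 ethyl (4E)-5,9-dimethyldeca-4,8-dienoate
Product: 16 (4E)-5,9-dimethyldeca-4,8-dien-1-ol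
Conditions: LiAlH4, Et2O, 0 °C
Reagents that add atoms: none
Why: Hydride reduction of the ester to the primary alcohol; isolated alkenes are inert.

Step 11
Reactants: 16 (4E)-5,9-dimethyldeca-4,8-dien-1-ol
Product: 17 (4E)-1-iodo-5,9-dimethyldeca-4,8-diene
Conditions: I2, PPh3, imidazole, CH2Cl2, 0 °C → rt
Reagents that add atoms: iodine, II
Why: Appel-type iodination of a primary alcohol through the alkoxyphosphonium ion.

Step 12
Reactants: 17 (4E)-1-iodo-5,9-dimethyldeca-4,8-diene
Product: 18 [(4E)-5,9-dimethyldeca-4,8-dien-1-yl]triphenylphosphonium iodide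
Conditions: PPh3, MeCN, reflux
Reagents that add atoms: triphenylphosphine, c1ccc(cc1)P(c1ccccc1)c1ccccc1
Why: SN2 quaternisation of triphenylphosphine by the primary iodide.

Step 13
Reactants: 18 [(4E)-5,9-dimethyldeca-4,8-dien-1-yl]triphenylphosphonium iodide
Product: 21 (5E)-6,10-dimethyl-2-(triphenyl-λ5-phosphanylidene)undeca-5,9-dienal, via phosphorus ylide 19 (not isolated), via formylphosphonium ethoxide 20 (not isolated)
Conditions: nBuLi (1.0 equiv), THF, −78 → 0 °C; then HCO2Et (3 equiv), 0 °C → rt
Reagents that add atoms: ethyl formate, CCOC=O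
Why: C-formylation of the unstabilised ylide with ethyl formate, after which the ethoxide released removes the now acidic α-proton to give the stabilised formyl ylide that carries C1′ and the whole side chain.

Step 14
Reactants: 13 (4R,5E)-4-(benzyloxy)-4-[(benzyloxy)methyl]-6-methoxyhex-5-enal; 21 (5E)-6,10-dimethyl-2-(triphenyl-λ5-phosphanylidene)undeca-5,9-dienal
Product: 22 (2E,6R,7E)-6-(benzyloxy)-6-[(benzyloxy)methyl]-2-[(3E)-4,8-dimethylnona-3,7-dien-1-yl]-8-methoxyocta-2,7-dienal
Conditions: benzene, K2CO3 (solid, trace), 60 °C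
Reagents that add atoms: none
Why: Wittig olefination with a stabilised α-formyl ylide is (E)-selective, proceeds under neutral conditions, and attacks the unhindered aliphatic aldehyde but not the hindered, conjugated enal it produces.

Step 15
Reactants: 22 (2E,6R,7E)-6-(benzyloxy)-6-[(benzyloxy)methyl]-2-[(3E)-4,8-dimethylnona-3,7-dien-1-yl]-8-methoxyocta-2,7-dienal
Product: 23 (4aS,7R,7aS)-7-(benzyloxy)-7-[(benzyloxy)methyl]-4-[(3E)-4,8-dimethylnona-3,7-dien-1-yl]-1-methoxy-1,4a,5,6,7,7a-hexahydrocyclopenta[c]pyran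
Conditions: toluene (0.01 M), K2CO3 (solid), 2,6-di-tert-butyl-4-methylphenol (cat.), degassed, sealed tube, 120 °C; no Lewis acid
Reagents that add atoms: none
Why: On heating, the s-cis (E)-enal O=CH–C1′=C3 acts as an electron-poor 1-oxadiene toward the electron-rich enol ether C2=CH–OMe in a concerted, asynchronous inverse-electron-demand oxa-Diels–Alder reaction, with C2–C3 bonding ahead of O–CH(OMe) bonding; the closest known reaction type is the enal plus vinyl ether dihydropyran synthesis in its tethered form, as used for cyclopenta[c]pyran acetals. The C5–C4 tether joins diene terminus C3 to dienophile carbon C2, so ring A closes in 5-exo fashion with respect to both π bonds, and ring B is the six-membered ring of the [4+2] itself, closed suprafacially by the O–C bond. Regiochemistry is fixed by polarity and tether (nucleophilic C2 to electrophilic C3), and the short tether should allow only the folded transition state that gives the cis ring fusion at C2/C3. The face is set by C1: with C5 held over the reacting face, the two-coordinate benzyloxy oxygen should take the inside position eclipsing the enol-ether double bond and the larger CH2OBn the outside, which places the C1 oxygen cis to the acetal carbon and gives (4aS,7aS). The step needs periselectivity over ene and cationic pathways and no ionisation of the tertiary allylic ether; high dilution, a solid base and the absence of Lewis acids such as Eu(fod)3 (trivalent europium) are chosen for this. The facial bias is expected to be only moderate, so the C2/C3 diastereomer must be removed by chromatography here, because it would become the enantiomer of the target once C1 is flattened.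

Step 16
Reactants: 23 (4aS,7R,7aS)-7-(benzyloxy)-7-[(benzyloxy)methyl]-4-[(3E)-4,8-dimethylnona-3,7-dien-1-yl]-1-methoxy-1,4a,5,6,7,7a-hexahydrocyclopenta[c]pyran
Product: 24 (4aS,7R,7aS)-4-[(3E)-4,8-dimethylnona-3,7-dien-1-yl]-7-(hydroxymethyl)-1-methoxy-1,4a,5,6,7,7a-hexahydrocyclopenta[c]pyran-7-ol
Conditions: Na, liquid NH3/THF, −78 °C; solid NH4Cl
Reagents that add atoms: none
Why: Birch-type dissolving-metal cleavage removes both benzyl ethers, while the isolated trisubstituted alkenes, the enol ether and the acetal are inert; the C1–O bond is no longer allylic after the cycloaddition and is kept.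

Step 17
Reactants: 24 (4aS,7R,7aS)-4-[(3E)-4,8-dimethylnona-3,7-dien-1-yl]-7-(hydroxymethyl)-1-methoxy-1,4a,5,6,7,7a-hexahydrocyclopenta[c]pyran-7-ol
Product: 25 [(4aS,7R,7aS)-7-acetoxy-4-[(3E)-4,8-dimethylnona-3,7-dien-1-yl]-1-methoxy-1,4a,5,6,7,7a-hexahydrocyclopenta[c]pyran-7-yl]methyl acetate
Conditions: Ac2O (excess), DMAP (1.5 equiv), Et3N, CH2Cl2, rt → 35 °C
Reagents that add atoms: acetic anhydride, CC(=O)OC(C)=O
Why: DMAP-catalysed acetylation takes the primary hydroxyl at once and the tertiary one on warming; this installs the acetate of the target and turns the C1 oxygen into a leaving group, under basic conditions that spare the acetal and the enol ether.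

Step 18
Reactants: 25 [(4aS,7R,7aS)-7-acetoxy-4-[(3E)-4,8-dimethylnona-3,7-dien-1-yl]-1-methoxy-1,4a,5,6,7,7a-hexahydrocyclopenta[c]pyran-7-yl]methyl acetate
Product: 27 [(3R)-2-formyl-3-[(2S,5E)-6,10-dimethyl-1-oxoundeca-5,9-dien-2-yl]cyclopent-1-en-1-yl]methyl acetate, via acetoxy dialdehyde 26 (not isolated)
Conditions: 0.5 M aq. HCl/THF, 0 °C; then Et3N to pH 8–9, 0 °C, short contact; pH 7 buffer
Reagents that add atoms: water, O
Why: Acid hydrolysis of the 2-methoxy-dihydropyran protonates the enol-ether carbon C1′ on the convex face of the cis-fused bicycle (syn to H-3, anti to the cyclopentane CH2), which sets C1′ as S; water then opens ring B to the 1,5-dialdehyde, and Et3N triggers E1cB loss of the tertiary acetate from the C2 enolate to give the C1=C2 enal, brief contact with a weak amine being enough for this leaving group and so sparing the enolisable C1′ centre.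

**Compound list**

1 | (3-bromopropoxy)(tert-butyl)dimethylsilane | BrCCCO[Si](C)(C)C(C)(C)C | starting material
2 | prop-2-yn-1-ol (propargyl alcohol) | C#CCO | starting material
3 | {3-[(tert-butyldimethylsilyl)oxy]propyl}magnesium bromide | Br[Mg]CCCO[Si](C)(C)C(C)(C)C | intermediate (not isolated)
4 | bromomagnesium alkoxide of 3-(bromomagnesio)-2-{3-[(tert-butyldimethylsilyl)oxy]propyl}prop-2-en-1-ol, Mg on the terminal carbon cis to CH2O | Br[Mg]/C=C(/CCCO[Si](C)(C)C(C)(C)C)CO[Mg]Br | intermediate (not isolated)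
5 | 5-[(tert-butyldimethylsilyl)oxy]-2-methylidenepentan-1-ol | C=C(CO)CCCO[Si](C)(C)C(C)(C)C | intermediate
6 | [(2S)-2-{3-[(tert-butyldimethylsilyl)oxy]propyl}oxiran-2-yl]methanol | CC(C)(C)[Si](C)(C)OCCC[C@]1(CO)CO1 | intermediate
7 | disodium salt of (2S)-5-[(tert-butyldimethylsilyl)oxy]-2-{[(4-methoxybenzyl)oxy]methyl}pentane-1,2-diol | [Na+].[Na+].CC(C)(C)[Si](C)(C)OCCC[C@]([O-])(C[O-])COCc1ccc(OC)cc1 | intermediate (not isolated)
8 | tert-butyl{[(4S)-4,5-bis(benzyloxy)-4-{[(4-methoxybenzyl)oxy]methyl}pentyl]oxy}dimethylsilane | CC(C)(C)[Si](C)(C)OCCC[C@](OCc1ccccc1)(COCc1ccccc1)COCc1ccc(OC)cc1 | intermediate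
9 | (2R)-2-(benzyloxy)-2-[(benzyloxy)methyl]-5-[(tert-butyldimethylsilyl)oxy]pentan-1-ol | CC(C)(C)[Si](C)(C)OCCC[C@](OCc1ccccc1)(COCc1ccccc1)CO | intermediate
10 | (2S)-2-(benzyloxy)-2-[(benzyloxy)methyl]-5-[(tert-butyldimethylsilyl)oxy]pentanal | CC(C)(C)[Si](C)(C)OCCC[C@](OCc1ccccc1)(COCc1ccccc1)C=O | intermediate
11 | tert-butyl{[(4R,5E)-4-(benzyloxy)-4-[(benzyloxy)methyl]-6-methoxyhex-5-en-1-yl]oxy}dimethylsilane | CC(C)(C)[Si](C)(C)OCCC[C@](OCc1ccccc1)(COCc1ccccc1)/C=C/OC | intermediate
12 | (4R,5E)-4-(benzyloxy)-4-[(benzyloxy)methyl]-6-methoxyhex-5-en-1-ol | OCCC[C@](OCc1ccccc1)(COCc1ccccc1)/C=C/OC | intermediate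
13 | (4R,5E)-4-(benzyloxy)-4-[(benzyloxy)methyl]-6-methoxyhex-5-enal | O=CCC[C@](OCc1ccccc1)(COCc1ccccc1)/C=C/OC | intermediate
14 | geranyl bromide, (2E)-1-bromo-3,7-dimethylocta-2,6-diene | CC(C)=CCC/C(C)=C/CBr | starting material
15 | ethyl (4E)-5,9-dimethyldeca-4,8-dienoate | CCOC(=O)CC/C=C(\C)CCC=C(C)C | intermediate
16 | (4E)-5,9-dimethyldeca-4,8-dien-1-ol | OCCC/C=C(\C)CCC=C(C)C | intermediate
17 | (4E)-1-iodo-5,9-dimethyldeca-4,8-diene | ICCC/C=C(\C)CCC=C(C)C | intermediate
18 | [(4E)-5,9-dimethyldeca-4,8-dien-1-yl]triphenylphosphonium iodide | [I-].CC(C)=CCC/C(C)=C/CCC[P+](c1ccccc1)(c1ccccc1)c1ccccc1 | intermediate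
19 | [(4E)-5,9-dimethyldeca-4,8-dien-1-ylidene]triphenylphosphorane | CC(C)=CCC/C(C)=C/CCC=P(c1ccccc1)(c1ccccc1)c1ccccc1 | intermediate (not isolated)
20 | [(5E)-6,10-dimethyl-1-oxoundeca-5,9-dien-2-yl]triphenylphosphonium ethoxide | CC[O-].CC(C)=CCC/C(C)=C/CCC(C=O)[P+](c1ccccc1)(c1ccccc1)c1ccccc1 | intermediate (not isolated)
21 | (5E)-6,10-dimethyl-2-(triphenyl-λ5-phosphanylidene)undeca-5,9-dienal | CC(C)=CCC/C(C)=C/CCC(C=O)=P(c1ccccc1)(c1ccccc1)c1ccccc1 | intermediate
22 | (2E,6R,7E)-6-(benzyloxy)-6-[(benzyloxy)methyl]-2-[(3E)-4,8-dimethylnona-3,7-dien-1-yl]-8-methoxyocta-2,7-dienal | O=C/C(CC/C=C(\C)CCC=C(C)C)=C/CC[C@](OCc1ccccc1)(COCc1ccccc1)/C=C/OC | intermediate (key-step precursor)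
23 | (4aS,7R,7aS)-7-(benzyloxy)-7-[(benzyloxy)methyl]-4-[(3E)-4,8-dimethylnona-3,7-dien-1-yl]-1-methoxy-1,4a,5,6,7,7a-hexahydrocyclopenta[c]pyran, cis-fused, acetal carbon undefined | C(OC[C@]1(OCc3ccccc3)[C@H]2C(OC)OC=C(CC/C=C(\C)CCC=C(C)C)[C@H]2CC1)c1ccccc1 | intermediate (key-step product)
24 | (4aS,7R,7aS)-4-[(3E)-4,8-dimethylnona-3,7-dien-1-yl]-7-(hydroxymethyl)-1-methoxy-1,4a,5,6,7,7a-hexahydrocyclopenta[c]pyran-7-ol | OC[C@]1(O)[C@H]2C(OC)OC=C(CC/C=C(\C)CCC=C(C)C)[C@H]2CC1 | intermediate
25 | [(4aS,7R,7aS)-7-acetoxy-4-[(3E)-4,8-dimethylnona-3,7-dien-1-yl]-1-methoxy-1,4a,5,6,7,7a-hexahydrocyclopenta[c]pyran-7-yl]methyl acetate | CC(=O)OC[C@]1(OC(C)=O)[C@H]2C(OC)OC=C(CC/C=C(\C)CCC=C(C)C)[C@H]2CC1 | intermediate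
26 | [(1R,2S,3R)-1-acetoxy-2-formyl-3-[(2S,5E)-6,10-dimethyl-1-oxoundeca-5,9-dien-2-yl]cyclopentyl]methyl acetate | CC(=O)OC[C@]1(OC(C)=O)[C@@H](C=O)[C@@H]([C@@H](C=O)CC/C=C(\C)CCC=C(C)C)CC1 | intermediate (not isolated)
27 | [(3R)-2-formyl-3-[(2S,5E)-6,10-dimethyl-1-oxoundeca-5,9-dien-2-yl]cyclopent-1-en-1-yl]methyl acetate (CNP0280859.1) | CC(=O)OCC1=C(C=O)[C@@H]([C@@H](C=O)CC/C=C(\C)CCC=C(C)C)CC1 | target

**Step count**

Total steps: 18. Longest linear sequence: 13 (steps 1–8 and 14–18); the side-chain branch (steps 9–13) joins at step 14.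

**Steps most likely to fail**

Step 15. Two processes threaten it. Rotation about the C1–C2 bond of the (E)-enol ether may let either the benzyloxy or the benzyloxymethyl group take the inside position, so that bond formation on the wrong face of C2 competes and, after C1 is flattened, shows up as loss of enantiomeric purity. Prolonged heating may also ionise the tertiary allylic ether. The fallback changes the dienophile geometry so that allylic 1,3-strain with a cis methoxy group forces the small alkoxy substituent inside. It sets out from aldehyde 10. Lithiated (methoxymethyl)diphenylphosphine oxide (LiN(iPr)2, THF, −78 °C) gives the β-hydroxy phosphine oxides. The diastereomer that eliminates to the (Z)-alkene, Horner–Wittig adduct F1, is separated and treated with KH in THF to give (Z)-enol ether F2. Bu4NF then gives (Z)-alcohol F3, Parikh–Doering oxidation gives (Z)-aldehyde F4, and Wittig reaction with 21 gives (Z)-precursor F5. Heating as in step 15 should give 23 as its other acetal epimer, where the route is rejoined.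

Step 18. If ring B opens at the acetal before the enol-ether carbon is protonated, an acyclic enol is released that ketonises without facial bias, and the base used for the elimination may enolise the C1′ aldehyde; both processes scramble C1′. The fallback separates the proton transfer from the ring opening. It sets out from 25. Methanol and a catalytic amount of pyridinium p-toluenesulfonate in CH2Cl2 at −20 °C add across the enol ether of the intact bicycle, the reaction type of tetrahydropyranyl ether formation, with the proton entering C1′ from the convex face, to give bis(methyl acetal) F6. This is hydrolysed with cold dilute aqueous HCl in THF and treated briefly with Et3N, and the route is rejoined at 27.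

Step 17. Acylation of the hindered tertiary hydroxyl may stall at the primary mono-acetate. The fallback makes the leaving group only at the moment of elimination. It sets out from 24. Ac2O in pyridine at 0 °C acetylates the primary hydroxyl alone to give mono-acetate F7. Cold dilute aqueous HCl in THF opens ring B to hydroxy dialdehyde F8. MsCl and Et3N at −20 °C convert the tertiary hydroxyl through the sulfene into mesylate F9, which loses methanesulfonate by E1cB in the same flask, the standard dehydration of an aldol, and the route is rejoined at 27.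

**Further compounds**

F1 | step 15 | Horner–Wittig adduct of 10, the β-hydroxy phosphine oxide diastereomer that gives the (Z)-enol ether | CC(C)(C)[Si](C)(C)OCCC[C@](OCc1ccccc1)(COCc1ccccc1)C(O)C(OC)P(=O)(c1ccccc1)c1ccccc1
F2 | step 15 | tert-butyl{[(4R,5Z)-4-(benzyloxy)-4-[(benzyloxy)methyl]-6-methoxyhex-5-en-1-yl]oxy}dimethylsilane | CC(C)(C)[Si](C)(C)OCCC[C@](OCc1ccccc1)(COCc1ccccc1)/C=C\OC
F3 | step 15 | (4R,5Z)-4-(benzyloxy)-4-[(benzyloxy)methyl]-6-methoxyhex-5-en-1-ol | OCCC[C@](OCc1ccccc1)(COCc1ccccc1)/C=C\OC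
F4 | step 15 | (4R,5Z)-4-(benzyloxy)-4-[(benzyloxy)methyl]-6-methoxyhex-5-enal | O=CCC[C@](OCc1ccccc1)(COCc1ccccc1)/C=C\OC
F5 | step 15 | (2E,6R,7Z)-6-(benzyloxy)-6-[(benzyloxy)methyl]-2-[(3E)-4,8-dimethylnona-3,7-dien-1-yl]-8-methoxyocta-2,7-dienal | O=C/C(CC/C=C(\C)CCC=C(C)C)=C/CC[C@](OCc1ccccc1)(COCc1ccccc1)/C=C\OC
F6 | step 18 | bis(methyl acetal) of 26, [(4S,4aR,7R,7aS)-7-acetoxy-4-[(3E)-4,8-dimethylnona-3,7-dien-1-yl]-1,3-dimethoxyoctahydrocyclopenta[c]pyran-7-yl]methyl acetate, H-4 cis to H-4a | CC(=O)OC[C@]1(OC(C)=O)[C@H]2C(OC)OC(OC)[C@@H](CC/C=C(\C)CCC=C(C)C)[C@H]2CC1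
F7 | step 17 | [(4aS,7R,7aS)-4-[(3E)-4,8-dimethylnona-3,7-dien-1-yl]-7-hydroxy-1-methoxy-1,4a,5,6,7,7a-hexahydrocyclopenta[c]pyran-7-yl]methyl acetate | CC(=O)OC[C@]1(O)[C@H]2C(OC)OC=C(CC/C=C(\C)CCC=C(C)C)[C@H]2CC1
F8 | step 17 | [(1R,2S,3R)-2-formyl-3-[(2S,5E)-6,10-dimethyl-1-oxoundeca-5,9-dien-2-yl]-1-hydroxycyclopentyl]methyl acetate | CC(=O)OC[C@]1(O)[C@@H](C=O)[C@@H]([C@@H](C=O)CC/C=C(\C)CCC=C(C)C)CC1
F9 | step 17 | [(1R,2S,3R)-2-formyl-3-[(2S,5E)-6,10-dimethyl-1-oxoundeca-5,9-dien-2-yl]-1-[(methylsulfonyl)oxy]cyclopentyl]methyl acetate | CC(=O)OC[C@]1(OS(C)(=O)=O)[C@@H](C=O)[C@@H]([C@@H](C=O)CC/C=C(\C)CCC=C(C)C)CC1
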